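The numbering is that of the carotenoids. The plan cuts C7–C8 and the C6–O bond together: the C6 hydroxyl oxygen is the former aldehyde oxygen of C7. It exploits two features. O5 and O6 are trans on the cyclohexane ring C1–C6, and the C6 carbinol ends the C7=C8–C9=C10–C11=O dienal, a vinylogous γ-hydroxy enal. In the key step a metallated prenal imine adds to enantiopure 5,6-epoxy-β-cyclocitral. The C7 alkoxide migrates onto C6 with inversion (Payne), and the new C6–C7 oxirane is opened by vinylogous E1cB elimination. One acid-free operation joins the chain, fixes the trans-diol regiospecifically, frees both tertiary hydroxyls and draws E-C7=C8. The precursor is a bicyclic C10 epoxy aldehyde.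

Key step: step 5

Remark: ring atoms are C1–C6, chain atoms C7–C15 then C15'–C10', and O5, O6, O7 are the oxygens on C5, C6, C7; dialdehyde 13, the C10 building block of industrial carotenoid synthesis, is taken as commercially available.

Step 1
Reactants: 1 β-cyclocitral (2,6,6-trimethylcyclohex-1-ene-1-carbaldehyde)
Product: 2 β-cyclogeraniol [(2,6,6-trimethylcyclohex-1-en-1-yl)methanol]
Conditions: NaBH4, MeOH, 0 °C
Reagents that add atoms: none
Why: Borohydride 1,2-reduction of a hindered enal to the allylic alcohol; no stereocentre is formed.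

Step 2
Reactants: 2 β-cyclogeraniol
Product: 3 [(1R,6R)-2,2,6-trimethyl-7-oxabicyclo[4.1.0]heptan-1-yl]methanol (oxirane on C5–C6, C5 R)
Conditions: Ti(OiPr)4 (10 mol %), D-(−)-diethyl tartrate (12 mol %), t-BuOOH (decane), 4 Å MS, CH2Cl2, −20 °C
Reagents that add atoms: tert-butyl hydroperoxide, CC(C)(C)OO
Why: Sharpless asymmetric epoxidation; 2 has the substituent pattern of geraniol (methyl cis and chain carbon C4 trans to CH2OH), for which L-(+)-tartrate gives the 3S oxirane, so D-(−)-tartrate should deliver oxygen to the face that makes C5 R, setting C5 and C6 together as the cis-fused oxirane.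

Step 3
Reactants: 3 epoxy alcohol
Product: 4 (1S,6R)-2,2,6-trimethyl-7-oxabicyclo[4.1.0]heptane-1-carbaldehyde (5,6-epoxy-β-cyclocitral)
Conditions: TPAP (5 mol %), NMO, 4 Å MS, CH2Cl2, rt
Reagents that add atoms: none
Why: Ley–Griffith oxidation is neutral, so the tetrasubstituted oxirane should survive, and the aldehyde has no α-hydrogen and cannot epimerise.

Step 4
Reactants: 5 3-methylbut-2-enal (prenal); 6 tert-butylamine
Product: 7 (E)-N-tert-butyl-3-methylbut-2-en-1-imine
Conditions: MgSO4, Et2O, 0 °C → rt
Reagents that add atoms: none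
Why: Imine condensation of an aldehyde with a primary amine, driven by the drying agent; the bulky N-tert-butyl group later shields C11 from 1,2-attack.

Step 5
Reactants: 4 epoxy aldehyde; 7 prenal tert-butylimine
Product: 12 (2E,4E)-5-[(1R,2R)-1,2-dihydroxy-2,6,6-trimethylcyclohexyl]-3-methylpenta-2,4-dienal, via azadienyllithium 8 (not isolated), via C8-aldolate 9 (not isolated), via spiro-oxirane alkoxide 10 (not isolated), via dienimine diolate 11 (not isolated)
Conditions: 7 (1.2 equiv), LDA (1.2 equiv), THF, −78 °C; 4, −78 → 0 °C; KHMDS (1.2 equiv), 0 °C → rt; AcOH–NaOAc buffer (pH 4.5), rt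
Reagents that add atoms: water, O
Why: Proposed new method: azadienyllithium 8 adds to the non-enolisable aldehyde 4 and, as in the known γ-selective aldol reaction of metallated enimines, the crowded α-adduct reverts on warming so that the C8-bonded aldolate 9 collects as both C7 epimers. O7 of 9 then attacks C6 anti to the oxirane C6–O bond (Payne rearrangement, known for metal alkoxides in aprotic solvents), and KHMDS removes a C8 proton of the resulting spiro-oxirane 10 so that the azadienyl anion expels O7 from C7 (vinylogous E1cB, closest known type the base isomerisation of β,γ-epoxy carbonyl compounds to γ-hydroxy enones); this strain-releasing, irreversible step drains the uphill Payne equilibrium. No ring of the target is closed; the transient C6–C7–O7 oxirane closes 3-exo-tet and is reopened in the same flask. C5 keeps the configuration from step 2 because its C–O bond is never broken, C6 is set by the stereospecific SN2 inversion, and C7 becomes sp2, so both aldol epimers converge on the one trans-diol. The step needs opening at C6 rather than C5 (attack at C5 would give the enantiomeric diol), which the one-carbon tether of O7 enforces, and it needs O7 to be kept, which holds because in excess base O7 is an oxide anion that cannot leave as it does in an ordinary aldol condensation. E geometry at C7=C8 and C9=C10 should follow from the s-trans azadienyl anion and from strain between a Z chain and the C1 gem-dimethyl group, and the buffered hydrolysis of 11 avoids the acid that turns such systems into 5,8-furanoid ethers.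

Step 6
Reactants: 13 (2E,4E,6E)-2,7-dimethylocta-2,4,6-trienedial; 14 diethyl {2-[methoxy(methyl)amino]-2-oxoethyl}phosphonate
Product: 16 (2E,4E,6E,8E)-N-methoxy-N,4,9-trimethyl-10-oxodeca-2,4,6,8-tetraenamide, via sodium phosphonate anion 15 (not isolated)
Conditions: 14, NaH, THF, 0 °C; added to 13 (2 equiv), 0 °C → rt
Reagents that add atoms: none
Why: Horner–Wadsworth–Emmons olefination, E-selective with the stabilised amide phosphonate, and the excess of the symmetric dialdehyde should hold it at mono-olefination.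

Step 7
Reactants: 16 aldehyde amide
Product: 17 (2E,4E,6E,8E)-10-hydroxy-N-methoxy-N,4,9-trimethyldeca-2,4,6,8-tetraenamide
Conditions: NaBH4, MeOH–THF, 0 °C
Reagents that add atoms: none
Why: Chemoselective borohydride 1,2-reduction of the aldehyde; the Weinreb amide and the tetraene are inert to NaBH4 at 0 °C.

Step 8
Reactants: 17 allylic alcohol
Product: 19 [(2E,4E,6E,8E)-10-[methoxy(methyl)amino]-2,7-dimethyl-10-oxodeca-2,4,6,8-tetraenyl]triphenylphosphonium bromide, via allylic bromide 18 (not isolated)
Conditions: CBr4 (1.1 equiv), PPh3 (2.3 equiv), CH2Cl2, 0 °C → rt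
Reagents that add atoms: triphenylphosphine, c1ccc(cc1)P(c1ccccc1)c1ccccc1; carbon tetrabromide, BrC(Br)(Br)Br
Why: Appel bromination of the primary allylic alcohol followed by SN2 quaternisation of the bromide by the excess phosphine in the same flask.

Step 9
Reactants: 12 C15 dihydroxy dienal; 19 C12 phosphonium bromide
Product: 21 all-E (5R,6R)-5,6-dihydroxy-N-methoxy-N-methyl-5,6-dihydro-10'-apo-β-caroten-10'-amide, via ylide 20 (not isolated)
Conditions: NaOMe, MeOH–CH2Cl2, 0 °C → rt, argon, dark
Reagents that add atoms: none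
Why: Wittig olefination with an ylide stabilised through the tetraenamide, which should favour the E C11=C12 bond, while methoxide leaves the tertiary hydroxyls and both stereocentres untouched.

Step 10
Reactants: 21 C27 Weinreb amide
Product: 23 all-E (5R,6R)-5,6-dihydroxy-5,6-dihydro-10'-apo-β-caroten-10'-al (CNP0235139.1), via aluminium hemiaminal 22 (not isolated)
Conditions: DIBAL-H (3.5 equiv), THF, −78 °C; Na2SO4·10H2O, −78 °C → rt
Reagents that add atoms: none
Why: Weinreb amide reduction; two equivalents of DIBAL-H are consumed by the hydroxyls, the third gives the chelated hemiaminal 22 that resists further reduction, and the aldehyde is released only in the neutral quench, which spares the acid-labile C6 allylic alcohol.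

Compound list
1 | β-cyclocitral (2,6,6-trimethylcyclohex-1-ene-1-carbaldehyde) | CC1=C(C=O)C(C)(C)CCC1 | starting material
2 | β-cyclogeraniol | CC1=C(CO)C(C)(C)CCC1 | intermediate
3 | [(1R,6R)-2,2,6-trimethyl-7-oxabicyclo[4.1.0]heptan-1-yl]methanol | OC[C@]1(O2)C(C)(C)CCC[C@]12C | intermediate
4 | (1S,6R)-2,2,6-trimethyl-7-oxabicyclo[4.1.0]heptane-1-carbaldehyde | O=C[C@]1(O2)C(C)(C)CCC[C@]12C | intermediate
5 | 3-methylbut-2-enal | CC(C)=CC=O | starting material
6 | tert-butylamine | CC(C)(C)N | starting material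
7 | (E)-N-tert-butyl-3-methylbut-2-en-1-imine | CC(C)=C/C=N/C(C)(C)C | intermediate
8 | azadienyllithium from 7 (γ-deprotonated, delocalised) | [Li+].[CH2-]C(C)=CC=NC(C)(C)C | intermediate
9 | lithium C8-aldolate of 4 and 8 (both C7 epimers, 5,6-oxirane intact) | [Li+].[O-]C(C/C(C)=C/C=N/C(C)(C)C)[C@]1(O2)C(C)(C)CCC[C@]12C | intermediate
10 | Payne-rearranged spiro C6–C7 oxirane, C5 lithium alkoxide | [Li+].CC(C)(C)/N=C/C=C(C)/CC1O[C@@]12C(C)(C)CCC[C@@]2(C)[O-] | intermediate
11 | lithium potassium 5,6-diolate of the N-tert-butylimine of 12 | [Li+].[K+].CC(C)(C)/N=C/C=C(C)/C=C/[C@@]1([O-])C(C)(C)CCC[C@@]1(C)[O-] | intermediate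
12 | (2E,4E)-5-[(1R,2R)-1,2-dihydroxy-2,6,6-trimethylcyclohexyl]-3-methylpenta-2,4-dienal | O=C/C=C(C)/C=C/[C@@]1(O)C(C)(C)CCC[C@@]1(C)O | intermediate
13 | (2E,4E,6E)-2,7-dimethylocta-2,4,6-trienedial | O=C/C(C)=C/C=C/C=C(C)/C=O | starting material
14 | diethyl {2-[methoxy(methyl)amino]-2-oxoethyl}phosphonate | CCOP(=O)(CC(=O)N(C)OC)OCC | starting material
15 | sodium salt of deprotonated 14 | [Na+].CCOP(=O)([CH-]C(=O)N(C)OC)OCC | intermediate
16 | (2E,4E,6E,8E)-N-methoxy-N,4,9-trimethyl-10-oxodeca-2,4,6,8-tetraenamide | CON(C)C(=O)/C=C/C(C)=C/C=C/C=C(C)/C=O | intermediate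
17 | (2E,4E,6E,8E)-10-hydroxy-N-methoxy-N,4,9-trimethyldeca-2,4,6,8-tetraenamide | CON(C)C(=O)/C=C/C(C)=C/C=C/C=C(C)/CO | intermediate
18 | (2E,4E,6E,8E)-10-bromo-N-methoxy-N,4,9-trimethyldeca-2,4,6,8-tetraenamide | CON(C)C(=O)/C=C/C(C)=C/C=C/C=C(C)/CBr | intermediate
19 | [(2E,4E,6E,8E)-10-[methoxy(methyl)amino]-2,7-dimethyl-10-oxodeca-2,4,6,8-tetraenyl]triphenylphosphonium bromide | [Br-].CON(C)C(=O)/C=C/C(C)=C/C=C/C=C(C)/C[P+](c1ccccc1)(c1ccccc1)c1ccccc1 | intermediate
20 | ylide from 19 | CON(C)C(=O)/C=C/C(C)=C/C=C/C=C(C)/[CH-][P+](c1ccccc1)(c1ccccc1)c1ccccc1 | intermediate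
21 | all-E (5R,6R)-5,6-dihydroxy-N-methoxy-N-methyl-5,6-dihydro-10'-apo-β-caroten-10'-amide | CON(C)C(=O)/C=C/C(C)=C/C=C/C=C(C)/C=C/C=C(C)/C=C/[C@@]1(O)C(C)(C)CCC[C@@]1(C)O | intermediate
22 | tris(diisobutylaluminium) derivative of 21: C10' O-aluminium hemiaminal, O5 and O6 aluminium alkoxides | CON(C)C(O[Al](CC(C)C)CC(C)C)/C=C/C(C)=C/C=C/C=C(C)/C=C/C=C(C)/C=C/[C@@]1(O[Al](CC(C)C)CC(C)C)C(C)(C)CCC[C@@]1(C)O[Al](CC(C)C)CC(C)C | intermediate
23 | all-E (5R,6R)-5,6-dihydroxy-5,6-dihydro-10'-apo-β-caroten-10'-al | CC(/C=C/C=O)=C\C=C\C=C(C)\C=C\C=C(C)\C=C\[C@@]1(O)C(C)(C)CCC[C@@]1(C)O | target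

Total steps: 10. Longest linear sequence: 6 (steps 1, 2, 3, 5, 9, 10).

Risk 1 (step 5, key step). The Payne migration at the fully substituted C6 may be slower than several side processes. These are retro-aldol drift, C-alkylation of C6 by the C8 carbanion, and base-induced isomerisation of the oxirane to an allylic alcohol. The fallback uses only known chemistry, sets out from 3 and returns at 12.
- An aqueous Payne rearrangement–hydroxide opening (NaOH, t-BuOH–H2O, reflux) should give (1R,2S)-2-(hydroxymethyl)-1,3,3-trimethylcyclohexane-1,2-diol F1 with the same inversion at C6.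
- Parikh–Doering oxidation of the only oxidisable hydroxyl gives (1R,2R)-1,2-dihydroxy-2,6,6-trimethylcyclohexane-1-carbaldehyde F2.
- Horner–Wadsworth–Emmons olefination with diethyl [(E)-3-cyano-2-methylprop-2-enyl]phosphonate gives (2E,4E)-5-[(1R,2R)-1,2-dihydroxy-2,6,6-trimethylcyclohexyl]-3-methylpenta-2,4-dienenitrile F3.
- DIBAL-H reduction of F3 gives 12.

Risk 2 (step 2). Facial selectivity may be poor, because the C1 gem-dimethyl group crowds the titanium-bound allylic alkoxide. The fallback replaces asymmetric catalysis by a classical resolution, sets out from 2 and returns at 3.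
- VO(acac)2/t-BuOOH epoxidation gives the racemic epoxy alcohol F4.
- Esterification with (S)-2-methoxy-2-phenylacetic acid (DCC, DMAP) gives the (1R,6R)-epoxy alcohol (S)-methoxyphenylacetate F5 and the (1S,6S)-epoxy alcohol (S)-methoxyphenylacetate F6, which are separated by chromatography or crystallisation.
- K2CO3/MeOH releases 3 from F5.

Risk 3 (step 9). E selectivity at the new C11=C12 bond may be incomplete, and the strongly delocalised ylide may react sluggishly. The fallback moves to a phosphonate carbanion under thermodynamic control, sets out from 17 and returns at 21.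
- PBr3 gives bromide 18, which is isolated this time.
- A Michaelis–Arbuzov reaction with P(OEt)3 gives diethyl [(2E,4E,6E,8E)-10-[methoxy(methyl)amino]-2,7-dimethyl-10-oxodeca-2,4,6,8-tetraenyl]phosphonate F7.
- Horner–Wadsworth–Emmons olefination of 12 (NaHMDS, THF, −78 → 0 °C) gives 21.

Further compounds
F1 | step 5 | (1R,2S)-2-(hydroxymethyl)-1,3,3-trimethylcyclohexane-1,2-diol | OC[C@@]1(O)C(C)(C)CCC[C@@]1(C)O
F2 | step 5 | (1R,2R)-1,2-dihydroxy-2,6,6-trimethylcyclohexane-1-carbaldehyde | O=C[C@@]1(O)C(C)(C)CCC[C@@]1(C)O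
F3 | step 5 | (2E,4E)-5-[(1R,2R)-1,2-dihydroxy-2,6,6-trimethylcyclohexyl]-3-methylpenta-2,4-dienenitrile | N#C/C=C(C)/C=C/[C@@]1(O)C(C)(C)CCC[C@@]1(C)O
F4 | step 2 | racemic (2,2,6-trimethyl-7-oxabicyclo[4.1.0]heptan-1-yl)methanol | OCC12OC1(C)CCCC2(C)C
F5 | step 2 | [(1R,6R)-2,2,6-trimethyl-7-oxabicyclo[4.1.0]heptan-1-yl]methyl (S)-2-methoxy-2-phenylacetate | CO[C@H](C(=O)OC[C@]1(O2)C(C)(C)CCC[C@]12C)c1ccccc1
F6 | step 2 | [(1S,6S)-2,2,6-trimethyl-7-oxabicyclo[4.1.0]heptan-1-yl]methyl (S)-2-methoxy-2-phenylacetate | CO[C@H](C(=O)OC[C@@]1(O2)C(C)(C)CCC[C@@]12C)c1ccccc1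
F7 | step 9 | diethyl [(2E,4E,6E,8E)-10-[methoxy(methyl)amino]-2,7-dimethyl-10-oxodeca-2,4,6,8-tetraenyl]phosphonate | CCOP(=O)(C/C(C)=C/C=C/C=C(C)/C=C/C(=O)N(C)OC)OCC
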